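The carbocycle of the isochromene-6,8-dione is opened at C6–C7: the C6 ketone beside the oxygen-bearing quaternary C7 is the retron of an intramolecular crossed benzoin reaction. The precursor is a monocyclic 4-ylidene-4H-pyran that carries a formylmethylidene arm (C5, C6) on C4a and a 2-oxopropanoyl arm (C8, C7, methyl) on C8a; it is assembled in one pot from a formyl ketone enolate and an ynone. A chiral triazolylidene turns the C6 aldehyde into an acyl anion equivalent that adds to the C7 ketone, which closes the six-membered ring, creates the α-ketol and sets the only stereocentre (7R) in one operation. O-Decanoylation finishes the synthesis.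

Key step: step 4

Remark: atom labels C1 to C8a are the isochromene positions of the target; the push–pull exocyclic C=C of 7 and 8 is taken to interconvert between E and Z at room temperature, and the Z form is drawn.

Step 1
Reactants: 1 3,3-dimethoxybutan-2-one
Product: 2 sodium 4,4-dimethoxy-3-oxopent-1-en-1-olate
Conditions: NaOEt, HCO2Et, Et2O, 0 °C to rt; the sodium salt is filtered off
Reagents that add atoms: ethyl formate CCOC=O; sodium ethoxide [Na+].[O-]CC
Why: Claisen formylation of a methyl ketone, which can enolise only at the methyl group because the other α-carbon is the quaternary ketal carbon, and which is driven by precipitation of the sodium enolate.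

Step 2
Reactants: 3 4,4-diethoxybut-1-yne; 4 octanoyl chloride
Product: 5 1,1-diethoxydodec-3-yn-5-one
Conditions: PdCl2(PPh3)2 (2 mol%), CuI (4 mol%), Et3N (1.2 equiv), THF, rt
Reagents that add atoms: none
Why: Acyl Sonogashira coupling of a terminal alkyne with an acid chloride should give the ynone directly, with the acetal untouched under the non-acidic conditions.

Step 3
Reactants: 2 sodium 4,4-dimethoxy-3-oxopent-1-en-1-olate; 5 1,1-diethoxydodec-3-yn-5-one
Product: 8 (2Z)-2-[6-heptyl-3-(2-oxopropanoyl)-4H-pyran-4-ylidene]acetaldehyde, via Michael adduct 6 (not isolated), via ketal-protected pyranylidene aldehyde 7 (not isolated)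
Conditions: EtOH, rt to 50 °C; then CF3CO2H, CH2Cl2, 0 °C; then H2O, rt
Reagents that add atoms: water O
Why: Michael addition of the stabilised formyl ketone enolate to the β-carbon of the ynone should give a 2-ene-1,5-dicarbonyl compound which, as in classical pyrylium syntheses, cyclodehydrates under acid through the formyl oxygen (more reactive and less hindered than the ketal-flanked ketone), loses the acidic proton of the 4-CH2 group to form the 4-ylidene-4H-pyran, and is unmasked by acetal and ketal hydrolysis to the push–pull aldehyde.

Step 4
Reactants: 8 (2Z)-2-[6-heptyl-3-(2-oxopropanoyl)-4H-pyran-4-ylidene]acetaldehyde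
Product: 9 (7R)-3-heptyl-7-hydroxy-7-methyl-6H-isochromene-6,8(7H)-dione
Conditions: cis-2-(pentafluorophenyl)-5a,10b-dihydro-4H,6H-indeno[2,1-b][1,2,4]triazolo[4,3-d][1,4]oxazin-2-ium tetrafluoroborate (C18H11BF9N3O, 15 mol%, using the enantiomer that gives 7R), Et3N (15 mol%), THF, rt, N2
Reagents that add atoms: none
Why: The triazolylidene freed by Et3N adds to the C6 aldehyde, proton transfer gives the acyl anion equivalent, this attacks the C7 ketone of the 2-oxopropanoyl group, and collapse of the adduct releases the carbene and the C6 ketone. The closest known reaction type is the catalytic enantioselective intramolecular crossed aldehyde–ketone benzoin cyclisation that gives six-membered α-hydroxy ketones with a quaternary carbinol carbon. The carbocyclic ring (C4a, C5, C6, C7, C8, C8a) closes in the 6-exo-trig mode at the C7 carbonyl. The new stereocentre C7 is set under catalyst control, the chiral carbene deciding which face of the C7 ketone is attacked; the two mirror-image salts are equally accessible, and the one that delivers 7R is the choice. The step needs attack at C7 and not at C8, which the substrate secures because C8 is a deactivated vinylogous ester carbonyl whose attack would need a strained five-membered ring, whereas C7 is activated by the neighbouring carbonyl. Only the aldehyde can give an acyl anion equivalent, its fully substituted β-carbon C4a blocks homoenolate chemistry, and the labile push–pull C=C lets all of 8 reach the reactive Z form.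

Step 5
Reactants: 9 (7R)-3-heptyl-7-hydroxy-7-methyl-6H-isochromene-6,8(7H)-dione; 10 decanoyl chloride
Product: 11 (7R)-3-heptyl-7-methyl-6,8-dioxo-7,8-dihydro-6H-isochromen-7-yl decanoate
Conditions: Et3N (2 equiv), DMAP (10 mol%), CH2Cl2, 0 °C to rt
Reagents that add atoms: none
Why: DMAP-catalysed O-acylation of the tertiary α-ketol with an acid chloride should give the ester, and since no bond to C7 is broken the 7R configuration is retained.

Compound list
1 | 3,3-dimethoxybutan-2-one | CC(=O)C(C)(OC)OC | starting material
2 | sodium 4,4-dimethoxy-3-oxopent-1-en-1-olate | [Na+].[O-]C=CC(=O)C(C)(OC)OC | intermediate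
3 | 4,4-diethoxybut-1-yne | C#CCC(OCC)OCC | starting material
4 | octanoyl chloride | CCCCCCCC(=O)Cl | starting material
5 | 1,1-diethoxydodec-3-yn-5-one | CCCCCCCC(=O)C#CCC(OCC)OCC | intermediate
6 | 3-(2,2-diethoxyethyl)-2-(2,2-dimethoxypropanoyl)-5-oxododec-3-enal (Michael adduct, E/Z mixture, present as its sodium enolate) | CCCCCCCC(=O)C=C(CC(OCC)OCC)C(C=O)C(=O)C(C)(OC)OC | intermediate
7 | (2Z)-2-[3-(2,2-dimethoxypropanoyl)-6-heptyl-4H-pyran-4-ylidene]acetaldehyde | O=C/C=C1/C=C(CCCCCCC)OC=C1C(=O)C(C)(OC)OC | intermediate
8 | (2Z)-2-[6-heptyl-3-(2-oxopropanoyl)-4H-pyran-4-ylidene]acetaldehyde | O=C/C=C1/C=C(CCCCCCC)OC=C1C(=O)C(C)=O | intermediate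
9 | (7R)-3-heptyl-7-hydroxy-7-methyl-6H-isochromene-6,8(7H)-dione | O[C@]1(C)C(=O)C=C2C=C(CCCCCCC)OC=C2C1=O | intermediate
10 | decanoyl chloride | CCCCCCCCCC(=O)Cl | starting material
11 | (7R)-3-heptyl-7-methyl-6,8-dioxo-7,8-dihydro-6H-isochromen-7-yl decanoate | CCCCCCCCCC(=O)O[C@]1(C)C(=O)C=C2C=C(CCCCCCC)OC=C2C1=O | target

Total step count: 5
Longest linear sequence: 4 steps (step 1 or step 2, then steps 3, 4 and 5)

Steps most likely to fail

Step 4. The push–pull aldehyde may form the acyl anion equivalent too slowly. In that case attack of the nucleophilic C5 on the C7 ketone (a five-membered aldol-type closure) could compete, or discrimination between the two faces of the ketone could be poor. The fallback closes the same C6–C7 bond reductively and sets out from 8. SmI2 (2.2 equiv, THF, t-BuOH, −78 °C) should reduce the 1,2-dione to its ketyl, which adds to the C6 aldehyde in a 6-exo pinacol cyclisation. This should give 3-heptyl-6,7-dihydroxy-7-methyl-6,7-dihydro-8H-isochromen-8-one F1 as a racemic diol. MnO2 in CH2Cl2 should then oxidise the allylic secondary carbinol at C6 to racemic 9. Its unwanted half, (7S)-3-heptyl-7-hydroxy-7-methyl-6H-isochromene-6,8(7H)-dione F2, is removed by preparative chromatography on a chiral stationary phase, and the route is rejoined at 9.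

Step 3. After the conjugate addition the ring may close the wrong way. Possible courses are a carbocyclic closure (attack of the C3 ketone enol on the unmasked or ionised C6 acetal carbon, leading towards a phenol) and closure through the ketone oxygen instead of the formyl oxygen. The fallback removes the enolisable C3 ketone and the acetal by carrying C3 and C4 as an alkyne; it sets out from 2. Cadiot–Chodkiewicz coupling of 1-nonyne with 3-bromoprop-2-yn-1-ol (CuCl 5 mol%, NH2OH·HCl, n-BuNH2, H2O/CH2Cl2, 0 °C) should give dodeca-2,4-diyn-1-ol F3. MnO2 in CH2Cl2 should oxidise it to dodeca-2,4-diynal F4. Conjugate addition of 2 to the β-alkyne carbon of this aldehyde (THF–EtOH, AcOH 1 equiv, 0 °C to rt), followed by 6-endo-dig oxa-Michael closure of the formyl enol oxygen onto the remaining alkyne (AgOTf 5 mol% if the closure lags), should lead directly to 7. The fallback comes back to the route at 7, which is hydrolysed to 8 by the aqueous acid stage of step 3.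

Step 2. Under the amine conditions of the coupling the ynone may isomerise through its propargylic CH2 to the allenone and then lose ethanol to a dienone. The fallback avoids amine base and sets out from 3. Deprotonation with n-BuLi (THF, −78 °C) and addition to octanal should give 1,1-diethoxydodec-3-yn-5-ol F5. Oxidation with Dess–Martin periodinane buffered with NaHCO3 (CH2Cl2, 0 °C) should then give the ynone, and the route is rejoined at 5.

Further compounds
F1 | step 4 | 3-heptyl-6,7-dihydroxy-7-methyl-6,7-dihydro-8H-isochromen-8-one (racemic, diastereomer mixture) | CCCCCCCC1=CC2=CC(O)C(C)(O)C(=O)C2=CO1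
F2 | step 4 | (7S)-3-heptyl-7-hydroxy-7-methyl-6H-isochromene-6,8(7H)-dione | O[C@@]1(C)C(=O)C=C2C=C(CCCCCCC)OC=C2C1=O
F3 | step 3 | dodeca-2,4-diyn-1-ol | CCCCCCCC#CC#CCO
F4 | step 3 | dodeca-2,4-diynal | CCCCCCCC#CC#CC=O
F5 | step 2 | 1,1-diethoxydodec-3-yn-5-ol (racemic) | CCCCCCCC(O)C#CCC(OCC)OCC
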